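A factor of 6.59 in the charge of Q, from birch to cedar at the same charge of D, went with a factor of 3.55 in c(L) at 90.0 s, so c(L) grew less than the charge. My decision for the next run hangs on that gap: do I raise the charge of Q, or does the extra Q merely sit there?

the same everywhere: D 1.2 mM
- birch: Q 0.0044 M; run made earlier
- cedar: Q 0.029 M; run made earlier
- north: Q 0.0050 M; time 3.0 min
- north-east: Q 0.010 M; time 3.0 min
- east: Q 0.020 M; time 3.0 min
- south-east: Q 0.040 M; time 3.0 min

- birch (time / s: L / %): 15.0: 8.3; 30.0: 19.1; 50.0: 33.2; 60.0: 39.6; 80.0: 50.4; 90.0: 54.4
- cedar (time / s: L / %): 10.0: 2.6; 20.0: 6.3; 30.0: 10.1; 50.0: 16.8; 60.0: 20.5; 90.0: 29.3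

(each reading ± 0.5 percentage points)

- [L] at the end for north, north-east, east, south-east, in this order
- how the row runs (falls, then rises / falls all the way / rises, then falls / hardly changes / rises all the way)

I go to logarithms, and there the gap becomes a single number: the charge exponent n, the slope of log c(L) against log charge of Q at a fixed time and fixed D, which is an apparent order in Q. From the birch and cedar readings at 90.0 s:

c(L) in birch = 2.39 mM, c(L) in cedar = 8.50 mM

n = log(cedar over birch, c(L)) / log(cedar over birch, charge) = 0.551 / 0.819 = 0.672

The readings at 30.0 s give 0.662, close to that, and I carry the exponent on to 3.0 min. That is a stretch, and so is south-east, whose charge lies above cedar's.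

Each doubling of the charge should then multiply c(L) by

factor per doubling = 1.59

and going from north to south-east should multiply it by

4.04

So the row rises, while the percent of Q turned falls to about half. I therefore charge south-east if I want the amount of L, and north if I want conversion.

The forecast gives 0.0038 M, 0.0072 M, 0.0126 M and 0.0189 M, a row that rises all the way, on the ground that “the rate rises less than in proportion to Q”.

The flasks give 0.00407 M, 0.00756 M, 0.0128 M and 0.0182 M, a row that rises all the way, and south-east over north is 4.47 against my 4.04.

    Q + D → X (k = 10.2 /M/s)
    X → D + L (k = 0.122 /s)
    D → G (k = 6.27 × 10⁻⁴ /s)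

Reckoned on the ends of the row, the exponent is 0.893 from north to north-east and 0.508 from east to south-east, and my n of 0.672 lies between the two. In north at 3.00 min, D has a half-life of 1.3 min against capture by Q, which is longer than the 0.095 min half-life of X, and X stands at 6.58 % of the catalyst there, while in south-east at 3.00 min it stands at 62.0 %.

(The numbers in the tables stem from a simulated flask for substances that don't exist; scatter was added.)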